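The synthesis rests on opening the four-membered ring (C3, C9, C1', C2'; fused to ring B) at C3–C9 and placing a carbonyl between these two benzylic carbons, which gives a 2-indanone. Forward, light expels CO from crystals of the enantiopure 2-indanone 9 and the lattice-held biradical closes C3–C9, so the ring contraction delivers benzocyclobutene 10 with the quaternary centre unchanged. Precursor 9 carries at its quaternary carbon (the future C3) the methyl ester, which stabilises the first radical and later becomes the C4 carbonyl, and the 3,5-dimethoxyphenoxymethyl arm (C2, O1, ring A). Its configuration is set by asymmetric hydroxymethylation. Saponification and Friedel–Crafts closure of ring C complete the target.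

Key step: step 6

Remark on numbering: homoisoflavanone numbering is used for the target (O1, C2, spiro C3, C4 carbonyl, C9 = cyclobutene CH2, C1' and C2' = ring-B carbons bonded to C9 and C3; ring A = chromanone arene, ring C = pyranone). Indanone numbering is used for 6–9.

Remark on configuration: 7, 9, 10, 11, 12 and 13 are all S, and step 6 proceeds with retention.

Assumption: the sense of induction of the step 4 catalyst on this substrate cannot be assigned in advance; the BINAP antipode that gives (S)-7 would be fixed by a pilot run.

Step 1
Reactants: 1 2-bromo-3,4-dimethoxybenzaldehyde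
Product: 3 (2-bromo-3,4-dimethoxyphenyl)acetonitrile, via tosylvinylformamide adduct 2 (not isolated)
Conditions: TosMIC, t-BuOK, DME, −50 °C; then MeOH, reflux
Reagents that add atoms: TosMIC (tosylmethyl isocyanide), Cc1ccc(cc1)S(=O)(=O)C[N+]#[C-]
Why: Van Leusen reductive cyanation, in which the TosMIC anion adds to the aldehyde, the oxazoline opens to the N-formyl ene-sulfone 2, and methanolysis with loss of sulfinate leaves the one-carbon-homologated nitrile, the aryl bromide and methyl ethers being inert to alkoxide.

Step 2
Reactants: 3 (2-bromo-3,4-dimethoxyphenyl)acetonitrile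
Product: 5 methyl 4-(2-bromo-3,4-dimethoxyphenyl)-3-oxobutanoate, via Blaise enamino ester 4 (not isolated)
Conditions: Zn dust (activated with cat. MsOH), BrCH2CO2Me (slow addition), THF, reflux; then 1 M aq. HCl, rt
Reagents that add atoms: methyl bromoacetate, COC(=O)CBr; water, O
Why: Blaise reaction, in which the zinc ester enolate adds to the nitrile and mild acid hydrolysis of the enaminate 4 gives the β-keto ester; slow addition limits self-condensation of the bromoester and deprotonation of the benzylic nitrile, and zinc dust does not insert into the aryl bromide.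

Step 3
Reactants: 5 methyl 4-(2-bromo-3,4-dimethoxyphenyl)-3-oxobutanoate
Product: 6 methyl 6,7-dimethoxy-2-oxo-2,3-dihydro-1H-indene-1-carboxylate (racemic, configurationally labile, largely enolised)
Conditions: Pd(OAc)2 (5 mol %), P(t-Bu)3·HBF4 (10 mol %), K3PO4, toluene, 90 °C, argon; AcOH quench
Reagents that add atoms: none
Why: Intramolecular palladium-catalysed α-arylation of a 1,3-dicarbonyl enolate (Buchwald–Hartwig type), in which zerovalent palladium inserts into the C–Br bond and C–C reductive elimination from a six-membered palladacycle closes the five-membered ring, as in oxindole formation from 2-haloanilides of β-dicarbonyl acids, the product being held as its stable enolate until the acidic quench.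

Step 4
Reactants: 6 methyl 6,7-dimethoxy-2-oxo-2,3-dihydro-1H-indene-1-carboxylate
Product: 7 methyl (S)-1-(hydroxymethyl)-6,7-dimethoxy-2-oxo-2,3-dihydro-1H-indene-1-carboxylate
Conditions: [Pd(BINAP)(H2O)2](OTf)2 (5 mol %; ligand antipode chosen to give (S)-7), 37% aq. HCHO, THF, −20 °C; used promptly
Reagents that add atoms: formaldehyde, C=O
Why: Direct catalytic asymmetric aldol reaction with formaldehyde (hydroxymethylation of a cyclic β-keto ester), in which the chiral O,O-enolate of divalent palladium exposes one face of C1 so that the quaternary centre is set by the BINAP ligand (catalyst control), while the non-basic medium disfavours retro-aldol loss of formaldehyde and reaction at C3.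

Step 5
Reactants: 7 methyl (S)-1-(hydroxymethyl)-6,7-dimethoxy-2-oxo-2,3-dihydro-1H-indene-1-carboxylate; 8 3,5-dimethoxyphenol
Product: 9 methyl (S)-1-[(3,5-dimethoxyphenoxy)methyl]-6,7-dimethoxy-2-oxo-2,3-dihydro-1H-indene-1-carboxylate
Conditions: PPh3, DIAD, toluene, 0 → 45 °C; then recrystallisation to enantiopurity (chiral HPLC control)
Reagents that add atoms: none
Why: Mitsunobu etherification, in which the primary alcohol is activated as its oxyphosphonium salt and displaced by the phenoxide in an SN2 reaction at a carbon that cannot eliminate, without the alkoxide and heat that would trigger retro-aldol or retro-Claisen cleavage of this α-hydroxymethyl β-keto ester; the stereocentre is not touched.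

Step 6
Reactants: 9 methyl (S)-1-[(3,5-dimethoxyphenoxy)methyl]-6,7-dimethoxy-2-oxo-2,3-dihydro-1H-indene-1-carboxylate
Product: 10 methyl (S)-7-[(3,5-dimethoxyphenoxy)methyl]-4,5-dimethoxybicyclo[4.2.0]octa-1,3,5-triene-7-carboxylate
Conditions: hν (312 nm lamps or medium-pressure Hg lamp with Pyrex filter, λ > 300 nm), powdered crystals between Pyrex plates or aqueous nanocrystalline suspension (CTAB below its cmc), 5–10 °C
Reagents that add atoms: none
Why: n→π* excitation of the ketone causes Norrish α-cleavage (type 1) of the C1–C2 bond of the indanone to a tertiary radical stabilised by the ester and an arylacetyl radical, which loses CO to leave the benzylic C9 radical, and the 1,4-biradical then recombines. The closest known reaction type is the solid-state photodecarbonylation of crystalline ketones with radical-stabilising α-substituents, which includes 2-indanones giving benzocyclobutenes and α-ester ketones with quaternary centres. The four-membered ring is closed by radical–radical coupling of the 1,4-biradical (C3–C9 bond) in a least-motion collapse, not by electrocyclisation of a relaxed o-quinodimethane. No new stereocentre is formed; the quaternary centre should be retained because the lattice holds the ester and the aryloxymethyl arm in place, so the radical centre cannot rotate about its bond to ring B before coupling. The step needs excitation of the ketone alone (the aryl ethers are nearly transparent above 300 nm), coupling faster than β-scission of the aryloxy group or relaxation to the o-quinodimethane, and a solid phase throughout; the exocyclic ester on C1 secures the first cleavage, which the ring-locked benzylic bond alone would not, and low temperature keeps the sample from melting.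

Step 7
Reactants: 10 methyl (S)-7-[(3,5-dimethoxyphenoxy)methyl]-4,5-dimethoxybicyclo[4.2.0]octa-1,3,5-triene-7-carboxylate
Product: 11 (S)-7-[(3,5-dimethoxyphenoxy)methyl]-4,5-dimethoxybicyclo[4.2.0]octa-1,3,5-triene-7-carboxylic acid
Conditions: LiOH·H2O, THF/MeOH/H2O, 50 °C; then 1 M HCl
Reagents that add atoms: lithium hydroxide, [Li+].[OH-] (its oxygen becomes the carboxyl OH)
Why: Saponification (BAc2 ester hydrolysis) of a hindered, non-enolisable methyl ester, where the absence of an α-hydrogen excludes both epimerisation and E1cB loss of the aryloxide, and the benzocyclobutene and aryl ethers are stable to aqueous base.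

Step 8
Reactants: 11 (S)-7-[(3,5-dimethoxyphenoxy)methyl]-4,5-dimethoxybicyclo[4.2.0]octa-1,3,5-triene-7-carboxylic acid
Product: 13 (S)-4,5,5',7'-tetramethoxyspiro[bicyclo[4.2.0]octa-1,3,5-triene-7,3'-chroman]-4'-one (CNP0192565.1), via mixed trifluoroacetic anhydride 12 (not isolated)
Conditions: TFAA, CH2Cl2, 0 °C → rt
Reagents that add atoms: none
Why: Intramolecular Friedel–Crafts acylation, in which the mixed anhydride 12 acylates the position ortho to the ether oxygen of the 3,5-dimethoxyphenoxy ring (activated by three oxygens, the two ortho sites being equivalent by symmetry) to close the six-membered ring C, without a strong Lewis acid that could decarbonylate the tertiary acyl group or open the benzocyclobutene; the stereocentre is untouched.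

Compound list
1 | 2-bromo-3,4-dimethoxybenzaldehyde | COc1ccc(C=O)c(Br)c1OC | starting material
2 | N-[2-(2-bromo-3,4-dimethoxyphenyl)-1-tosylethenyl]formamide (as potassium salt in the flask) | COc1ccc(C=C(NC=O)S(=O)(=O)c2ccc(C)cc2)c(Br)c1OC | intermediate (not isolated)
3 | (2-bromo-3,4-dimethoxyphenyl)acetonitrile | COc1ccc(CC#N)c(Br)c1OC | intermediate
4 | methyl (Z)-3-amino-4-(2-bromo-3,4-dimethoxyphenyl)but-2-enoate (as zinc enaminate in the flask) | COC(=O)/C=C(\N)Cc1ccc(OC)c(OC)c1Br | intermediate (not isolated)
5 | methyl 4-(2-bromo-3,4-dimethoxyphenyl)-3-oxobutanoate | COC(=O)CC(=O)Cc1ccc(OC)c(OC)c1Br | intermediate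
6 | methyl 6,7-dimethoxy-2-oxo-2,3-dihydro-1H-indene-1-carboxylate (racemic, labile) | COC(=O)C1C(=O)Cc2ccc(OC)c(OC)c21 | intermediate
7 | methyl (S)-1-(hydroxymethyl)-6,7-dimethoxy-2-oxo-2,3-dihydro-1H-indene-1-carboxylate | OC[C@@]1(C(=O)Cc2ccc(OC)c(OC)c21)C(=O)OC | intermediate
8 | 3,5-dimethoxyphenol | COc1cc(O)cc(OC)c1 | starting material
9 | methyl (S)-1-[(3,5-dimethoxyphenoxy)methyl]-6,7-dimethoxy-2-oxo-2,3-dihydro-1H-indene-1-carboxylate | COc1cc(OC)cc(c1)OC[C@@]1(C(=O)Cc2ccc(OC)c(OC)c21)C(=O)OC | intermediate (key-step precursor)
10 | methyl (S)-7-[(3,5-dimethoxyphenoxy)methyl]-4,5-dimethoxybicyclo[4.2.0]octa-1,3,5-triene-7-carboxylate | COc1cc(OC)cc(c1)OC[C@@]1(Cc2ccc(OC)c(OC)c21)C(=O)OC | intermediate (key-step product)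
11 | (S)-7-[(3,5-dimethoxyphenoxy)methyl]-4,5-dimethoxybicyclo[4.2.0]octa-1,3,5-triene-7-carboxylic acid | COc1cc(OC)cc(c1)OC[C@@]1(Cc2ccc(OC)c(OC)c21)C(=O)O | intermediate
12 | (S)-7-[(3,5-dimethoxyphenoxy)methyl]-4,5-dimethoxybicyclo[4.2.0]octa-1,3,5-triene-7-carboxylic trifluoroacetic anhydride | COc1cc(OC)cc(c1)OC[C@@]1(Cc2ccc(OC)c(OC)c21)C(=O)OC(=O)C(F)(F)F | intermediate (not isolated)
13 | (S)-4,5,5',7'-tetramethoxyspiro[bicyclo[4.2.0]octa-1,3,5-triene-7,3'-chroman]-4'-one | COc1cc(OC)c2c(c1)OC[C@@]1(Cc3ccc(OC)c(OC)c31)C2=O | target

Total step count: 8. Longest linear sequence: 8 steps (1 → 13); phenol 8 enters at step 5.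

Steps most likely to fail

Step 6. The solid-state reaction depends on 9 packing in a lattice that permits α-cleavage and CO loss yet holds the biradical. The compound may not crystallise in such a form, or the irradiated solid may soften as product accumulates. The biradical would then relax to a freely rotating o-quinodimethane, with loss of configuration and dimerisation. Expulsion of the aryloxy radical by β-scission is a further leak. The fallback sets out from 9 and uses a Wolff ring contraction in place of CO extrusion. Regitz diazo transfer at the C3 methylene (p-ABSA, DBU, MeCN, 0 °C) would give methyl (S)-3-diazo-1-[(3,5-dimethoxyphenoxy)methyl]-6,7-dimethoxy-2-oxo-2,3-dihydro-1H-indene-1-carboxylate F1. Photochemical Wolff rearrangement in THF/H2O (hν, 350 nm) should shift the quaternary carbon with retention, and water traps the ketene as (7S)-7-[(3,5-dimethoxyphenoxy)methyl]-4,5-dimethoxy-7-(methoxycarbonyl)bicyclo[4.2.0]octa-1,3,5-triene-8-carboxylic acid F2 (C8 epimers, of no consequence). Coupling with N-hydroxypyridine-2-thione (DCC, DMAP, CH2Cl2) would give the thiohydroxamate (Barton) ester F3. Barton reductive decarboxylation (visible light, t-BuSH, toluene) then removes the extra carboxyl and returns to the route at 10.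

Step 4. Facial discrimination by the catalyst may be insufficient on this α-aryl β-keto ester, and reversible aldol addition (loss and re-addition of formaldehyde) may erode the enantiomeric purity. The fallback sets out from 6 and replaces asymmetric catalysis by resolution. Base-catalysed hydroxymethylation (formalin, cat. KHCO3, THF, 0 °C) would give racemic methyl 1-(hydroxymethyl)-6,7-dimethoxy-2-oxo-2,3-dihydro-1H-indene-1-carboxylate F4. Mitsunobu coupling with 8 under the step 5 conditions would give racemic methyl 1-[(3,5-dimethoxyphenoxy)methyl]-6,7-dimethoxy-2-oxo-2,3-dihydro-1H-indene-1-carboxylate F5. Preparative SFC on a chiral stationary phase (amylose tris(3,5-dimethylphenylcarbamate)) would separate the enantiomers; the R enantiomer is set aside and the S enantiomer rejoins the route at 9.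

Step 5. SN2 displacement at the neopentyl carbon may be slow. The oxyphosphonium intermediate could then be diverted (alkylation of the hydrazide, attack by the enolisable C3 position), and unreacted alcohol could lose formaldehyde by retro-aldol cleavage. The fallback sets out from 7 and forms the aryl–oxygen bond in place of the alkyl–oxygen bond by Chan–Lam coupling. The conditions are potassium (3,5-dimethoxyphenyl)trifluoroborate, Cu(OAc)2 (divalent copper, catalytic), DMAP, 4 Å molecular sieves, O2, CH2Cl2, rt. This gives 9 directly and makes no new compound, F0.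

Further compounds
F1 | step 6 | methyl (S)-3-diazo-1-[(3,5-dimethoxyphenoxy)methyl]-6,7-dimethoxy-2-oxo-2,3-dihydro-1H-indene-1-carboxylate | COc1cc(OC)cc(c1)OC[C@@]1(C(=O)C(=[N+]=[N-])c2ccc(OC)c(OC)c21)C(=O)OC
F2 | step 6 | (7S)-7-[(3,5-dimethoxyphenoxy)methyl]-4,5-dimethoxy-7-(methoxycarbonyl)bicyclo[4.2.0]octa-1,3,5-triene-8-carboxylic acid (C8 epimers) | COc1cc(OC)cc(c1)OC[C@@]1(C(C(=O)O)c2ccc(OC)c(OC)c21)C(=O)OC
F3 | step 6 | methyl (7S)-7-[(3,5-dimethoxyphenoxy)methyl]-4,5-dimethoxy-8-{[(2-thioxopyridin-1(2H)-yl)oxy]carbonyl}bicyclo[4.2.0]octa-1,3,5-triene-7-carboxylate (C8 epimers) | COc1cc(OC)cc(c1)OC[C@@]1(C(C(=O)ON3C=CC=CC3=S)c2ccc(OC)c(OC)c21)C(=O)OC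
F4 | step 4 | racemic methyl 1-(hydroxymethyl)-6,7-dimethoxy-2-oxo-2,3-dihydro-1H-indene-1-carboxylate | OCC1(C(=O)Cc2ccc(OC)c(OC)c21)C(=O)OC
F5 | step 4 | racemic methyl 1-[(3,5-dimethoxyphenoxy)methyl]-6,7-dimethoxy-2-oxo-2,3-dihydro-1H-indene-1-carboxylate | COc1cc(OC)cc(c1)OCC1(C(=O)Cc2ccc(OC)c(OC)c21)C(=O)OC
F0 | step 5 | none | none
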